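- You are asked which flask ends best by the share of target in target plus trapped intermediate.

in all of them: partner 1.30 equiv; capture agent 0.0198 M; time 5.0 min

|  | substrate | remark | temperature |
|---|---|---|---|
| north-east | 0.066 M (fed, over 4.0 min) | the addition at 0 °C, then warmed to 20 °C; the feed brings no volume worth counting |  |
| west | 0.066 M (fed, over 4.0 min) | all else is in the flask from the start; the feed brings no volume worth counting | 20 °C |
| south | 0.066 M | everything together at the start at 0 °C, warmed to 20 °C at 4.0 min |  |
| north | 0.066 M (in portions, 3, over 4.0 min) | first portion at the start, last at 4.0 min | 20 °C |
| south-east | 0.066 M | everything together at the start | 20 °C |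

* the best flask by share of target in target plus trapped intermediate; "all alike" if 1.5 percentage points covers them all (north-east / west / south / north / south-east / all alike)
* share of target in target plus trapped intermediate at the end, north-east
* share of target in target plus trapped intermediate at the end, west
* share of target in target plus trapped intermediate at the end, south
* share of target in target plus trapped intermediate at the end, north
* share of target in target plus trapped intermediate at the end, south-east

- where a step has two of a species, its rate is k times that concentration squared, and two are used at each turn
- the list of constants is for 20 °C, to be carried to other temperatures by the activation energies and enthalpies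

    open intermediate + capture agent → trapped intermediate (k1 = 0.22 M⁻¹ s⁻¹, Ea1 = 57.0 kJ mol⁻¹)
    open intermediate + second intermediate ⇌ target (K2 = 360 M⁻¹, k2 = 3.6 M⁻¹ s⁻¹, Ea2 = 55.0 kJ mol⁻¹, ΔH2 = −67.0 kJ mol⁻¹)
    2 second intermediate → homo product (k3 = 3.4 M⁻¹ s⁻¹, Ea3 = 43.0 kJ mol⁻¹)
    substrate + second intermediate → side product (k4 = 0.083 M⁻¹ s⁻¹, Ea4 = 56.0 kJ mol⁻¹)
    partner → second intermediate (k5 = 0.12 s⁻¹, Ea5 = 68.0 kJ mol⁻¹)
    substrate → open intermediate (k6 = 0.053 s⁻¹, Ea6 = 80.0 kJ mol⁻¹)
    (constants at 20 °C)

- Turn the question round: what would have to be true for trapped intermediate to outweigh target? Each capture uses one capture agent, and the flask holds 0.0198 M of it against a whole substrate charge of 0.066 M, so c(capture agent)/c(substrate) = 30.0% is the capture ceiling, the part of the substrate charged that can stand as trapped intermediate. Capture agent is the limiting reagent of that step.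
- So the large term is bounded, and you compute only the small one: the share is at least target/(target + ceiling), and trapped intermediate outweighs target only where target stands below the ceiling.
- How far is a flask from that? In south-east, the half-life of open intermediate under capture, 2.7 min, is shorter than the run of 5.0 min, so I expect capture to work through much of its charge there, and that flask passes 0.5 if its target tops the ceiling.
- In west, the feed lasts 29 lifetimes of the partner, so the partner is released long before the substrate is in, and I expect target below the ceiling and a share under 0.5. My reckoning stops at these bounds and gives no figure for each flask.
- The forecast says south, with 68% for north-east, 21% for west, 73% for south, 36% for north and 53% for south-east, on the ground that “the cold flasks win, with south narrowly ahead because all its substrate is present from the start”.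
- The simulation gives south as best, with 72.5%, then north-east 58.4%, south-east 55.5%, north 38.9% and west 23.0%. North-east stands 9.6 percentage points below the forecast, holding target 17.9% and trapped intermediate 12.8%. South-east holds target 31.3%, above the ceiling; west holds 7.21%, below it.

- South has not come to rest at 5.00 min: 58% of its capture agent remains, and its trapped intermediate stands at 12.6%. After 50.0 min, south holds capture agent 0%, trapped intermediate 30.0% and target 10.1%, down from 33.2%. Target over target plus ceiling then reckons to 25.2%, and the share in the flask is 25.3%. West, with target 5.33% and trapped intermediate 30.0% at that time, reckons to 15.1%, and its share in the flask is 15.1%.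

(The constants stand for no real mixture.)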